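**Plan**

1. Cuts: first the upper interflavan bond (top C4–middle C8); then both bonds at C4 of the middle unit (C4–C4a inside ring C and C4–C8 of the bottom unit); then the O1–C2 aryl ether and the C2–aryl bond of the acyclic chain that is left.
2. Enabling feature: C4 of the middle unit is a methine bonded to two phloroglucinol-type carbons (C4a of its own ring A and C8 of ring A of the bottom unit). It is therefore an aldehyde carbon that has been arylated twice, the first time through the O1–C2 tether.
3. Forward: aryl Grignard plus (R)-glyceraldehyde acetonide, Mitsunobu etherification with 3,5-bis(benzyloxy)phenol, acetonide removal and oxidation give an acyclic 2-hydroxy-3-aryloxy aldehyde. One acid-mediated operation then closes ring C of the middle unit (the only ring made in the route) and joins benzylated catechin. The epiafzelechin unit is added through its 4-(2-ethoxyethoxy) derivative, and hydrogenolysis ends the route.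
4. Stereochemistry: middle C3 from (R)-glyceraldehyde; middle C2 by Felkin–Anh addition followed by Mitsunobu inversion; middle C4 and top C4 by attack anti to the C3 oxygen on flavan-4-yl cations; all other centres from (+)-catechin and (−)-epiafzelechin.
5. Helpers: the acetonide (removed in step 4), the aldehyde oxidation level at C4 (consumed in step 6) and eleven benzyl ethers (removed in step 10).

Key step: step 6

Assumption: (−)-epiafzelechin (13) and (R)-2,3-O-isopropylideneglyceraldehyde (4) are taken as purchasable; 4 is distilled just before use because it oligomerises on standing.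

**Route**

Step 1
Reactants: 1 (+)-catechin
Product: 2 5,7,3′,4′-tetra-O-benzyl-(+)-catechin
Conditions: BnBr (4.4 equiv), K2CO3, DMF, 0 °C → rt
Reagents that add atoms: benzyl bromide, BrCc1ccccc1
Why: Williamson etherification in which K2CO3 deprotonates only the four phenols, so the aliphatic 3-OH stays free and no stereocentre is touched.

Step 2
Reactants: 3 4-bromo-1,2-bis(benzyloxy)benzene; 4 (R)-2,2-dimethyl-1,3-dioxolane-4-carbaldehyde
Product: 6 (S)-[3,4-bis(benzyloxy)phenyl][(4R)-2,2-dimethyl-1,3-dioxolan-4-yl]methanol (anti isomer), via arylmagnesium bromide 5 (not isolated)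
Conditions: Mg, THF, reflux; then 4, THF, −78 °C; H2O work-up; chromatography
Reagents that add atoms: none
Why: Grignard addition to an α-alkoxy aldehyde under Felkin–Anh (non-chelation) control, in which the aryl group attacks anti to the dioxolane C–O bond and should favour the anti (1S) carbinol; the minor syn epimer is removed by chromatography.

Step 3
Reactants: 6 anti carbinol; 7 3,5-bis(benzyloxy)phenol
Product: 8 (4R)-4-{(R)-[3,5-bis(benzyloxy)phenoxy][3,4-bis(benzyloxy)phenyl]methyl}-2,2-dimethyl-1,3-dioxolane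
Conditions: PPh3, DIAD, toluene, 0 °C → rt
Reagents that add atoms: none
Why: Mitsunobu etherification, in which the phenol displaces the oxyphosphonium of the benzylic alcohol by SN2 with inversion; this sets the future C2 (R) and the threo O1/O3 relationship of a 2,3-cis flavan, and toluene at low temperature disfavours ionisation.

Step 4
Reactants: 8 aryl ether acetonide
Product: 9 (2R,3R)-3-[3,5-bis(benzyloxy)phenoxy]-3-[3,4-bis(benzyloxy)phenyl]propane-1,2-diol
Conditions: AcOH/H2O/THF (4:1:1), 40 °C
Reagents that add atoms: none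
Why: Acid-catalysed hydrolysis of a terminal acetonide under conditions mild enough to leave the benzyl ethers and the benzylic aryl ether intact; no stereocentre is touched.

Step 5
Reactants: 9 diol
Product: 10 (2S,3R)-3-[3,5-bis(benzyloxy)phenoxy]-3-[3,4-bis(benzyloxy)phenyl]-2-hydroxypropanal
Conditions: TEMPO (0.1 equiv), PhI(OAc)2 (1.1 equiv), CH2Cl2, 0 °C → rt; used crude
Reagents that add atoms: none
Why: Oxoammonium (TEMPO/PhI(OAc)2) oxidation, which is selective for the primary over the secondary alcohol and stops at the aldehyde in dry CH2Cl2; the non-basic medium should avoid β-elimination of the aryloxide and epimerisation at C3.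

Step 6
Reactants: 10 hydroxy aldehyde; 2 5,7,3′,4′-tetra-O-benzyl-(+)-catechin
Product: 12 5,7,3′,4′-tetra-O-benzyl-(−)-epicatechin-(4β→8)-5,7,3′,4′-tetra-O-benzyl-(+)-catechin, via flavan-3,4-diol 11 (not isolated)
Conditions: BF3·OEt2 (0.5 equiv), 2 (3 equiv), 4 Å MS, CH2Cl2, −78 → −20 °C
Reagents that add atoms: none
Why: Proposed new method: BF3 activates the aldehyde of 10 towards the tethered 3,5-bis(benzyloxy)phenoxy ring, whose carbon ortho to O1 (the future C4a) carries three activating oxygens and attacks C4 in a 6-exo-trig Friedel–Crafts hydroxyalkylation that closes ring C through the new C4–C4a bond and gives flavan-3,4-diol 11; the 4-OH of 11, ortho and para to the 5- and 7-benzyloxy groups, then ionises to the flavan-4-yl cation (a quinone-methide-type oxocarbenium), which C8 of 2 traps to form the interflavan bond. The closest known reaction types are the acid-mediated twofold arylation of aldehydes to diarylmethanes and the condensation of flavan-3,4-diols or 4-alkoxyflavans with flavan-3-ols; the new element is that the flavan ring itself is made in this way from an acyclic 2-hydroxy-3-aryloxy aldehyde. C2 and C3 are carried in unchanged from 10 because no bond to them is broken, and the new C4 centre is set in the second arylation: in the half-chair cation with the C2 aryl group equatorial and the C3 hydroxyl axial, 2 approaches anti to the axial C3–O bond and should give the 3,4-trans (4β) product, as is general for 2,3-cis flavan-4-yl cations, while the C4 configuration of 11 is erased on ionisation. The step needs ring closure to outrun ionisation of the acyclic C2–O1 benzylic ether and intermolecular consumption of the aldehyde; the six-membered closure onto a phloroglucinol-type ring is entropically favoured, the hydroxyl and formyl groups next to C2 retard ionisation there, and if 2 adds to the aldehyde first the resulting carbinol ionises to a cation of the same type that C4a closes to the same product. Regiochemistry rests on the symmetry of the tethered ring (both positions ortho to O1 are equivalent and the para position cannot reach C4), on the higher nucleophilicity of C8 over C6 in 2, and on the excess of 2, which suppresses attack of the product on the cation.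

Step 7
Reactants: 13 (−)-epiafzelechin
Product: 14 5,7,4′-tri-O-benzyl-(−)-epiafzelechin
Conditions: BnBr (3.3 equiv), K2CO3, DMF, 0 °C → rt
Reagents that add atoms: benzyl bromide, BrCc1ccccc1
Why: Williamson etherification selective for the three phenols over the aliphatic 3-OH; no stereocentre is touched.

Step 8
Reactants: 14 tri-O-benzyl-epiafzelechin
Product: 15 (2R,3R,4S)-5,7,4′-tri-O-benzyl-4β-(2-ethoxyethoxy)epiafzelechin (3,4-trans)
Conditions: DDQ (2 equiv), 2-ethoxyethanol (5 equiv), CH2Cl2, rt
Reagents that add atoms: 2-ethoxyethanol, CCOCCO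
Why: DDQ benzylic oxidation by hydride abstraction at C4 (activated by the ring A oxygens), with the cation captured by 2-ethoxyethanol anti to the C3 hydroxyl to give the 3,4-trans (4β) ether, as established for benzylated flavan-3-ols.

Step 9
Reactants: 15 4-(2-ethoxyethoxy) electrophile; 12 dimer (1.5–2 equiv, excess recovered)
Product: 16 5,7,4′-tri-O-benzyl-epiafzelechin-(4β→8)-5,7,3′,4′-tetra-O-benzyl-epicatechin-(4β→8)-5,7,3′,4′-tetra-O-benzyl-catechin
Conditions: TMSOTf (0.2 equiv), CH2Cl2, −78 → −20 °C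
Reagents that add atoms: none
Why: Lewis acid-promoted Friedel–Crafts flavanylation (the standard interflavan coupling), in which TMSOTf ionises the 4-alkoxy group of 15 and C8 of the upper unit of 12, the most nucleophilic free position, attacks anti to the C3 hydroxyl to set top C4 (4β, 3,4-trans); the excess of 12 limits further chain growth.

Step 10
Reactants: 16 undeca-O-benzyl trimer
Product: 17 epiafzelechin-(4β→8)-epicatechin-(4β→8)-catechin (CNP0158921.1)
Conditions: H2 (1 atm), Pd(OH)2/C, THF/MeOH/H2O, rt; filtration, lyophilisation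
Reagents that add atoms: none
Why: Catalytic hydrogenolysis of the eleven benzyl ethers under neutral conditions, which is precedented to leave interflavan bonds, the ring C ethers and all stereocentres of benzylated proanthocyanidins untouched.

**Compound list**

1 | (+)-catechin | c1c(O)cc(O)c2c1O[C@H](c1ccc(O)c(O)c1)[C@@H](O)C2 | starting material
2 | 5,7,3′,4′-tetra-O-benzyl-(+)-catechin | c1c(OCc5ccccc5)cc(OCc5ccccc5)c2c1O[C@H](c1ccc(OCc5ccccc5)c(OCc5ccccc5)c1)[C@@H](O)C2 | intermediate
3 | 4-bromo-1,2-bis(benzyloxy)benzene | Brc1ccc(OCc2ccccc2)c(OCc2ccccc2)c1 | starting material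
4 | (R)-2,2-dimethyl-1,3-dioxolane-4-carbaldehyde | O=C[C@H]1COC(C)(C)O1 | starting material
5 | [3,4-bis(benzyloxy)phenyl]magnesium bromide | Br[Mg]c1ccc(OCc2ccccc2)c(OCc2ccccc2)c1 | intermediate (not isolated)
6 | (S)-[3,4-bis(benzyloxy)phenyl][(4R)-2,2-dimethyl-1,3-dioxolan-4-yl]methanol | O[C@@H](c1ccc(OCc2ccccc2)c(OCc2ccccc2)c1)[C@H]1COC(C)(C)O1 | intermediate
7 | 3,5-bis(benzyloxy)phenol | Oc1cc(OCc2ccccc2)cc(OCc2ccccc2)c1 | starting material
8 | (4R)-4-{(R)-[3,5-bis(benzyloxy)phenoxy][3,4-bis(benzyloxy)phenyl]methyl}-2,2-dimethyl-1,3-dioxolane | c1c(OCc2ccccc2)cc(OCc2ccccc2)cc1O[C@H](c1ccc(OCc2ccccc2)c(OCc2ccccc2)c1)[C@H]1COC(C)(C)O1 | intermediate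
9 | (2R,3R)-3-[3,5-bis(benzyloxy)phenoxy]-3-[3,4-bis(benzyloxy)phenyl]propane-1,2-diol | c1c(OCc2ccccc2)cc(OCc2ccccc2)cc1O[C@H](c1ccc(OCc2ccccc2)c(OCc2ccccc2)c1)[C@H](O)CO | intermediate
10 | (2S,3R)-3-[3,5-bis(benzyloxy)phenoxy]-3-[3,4-bis(benzyloxy)phenyl]-2-hydroxypropanal | c1c(OCc2ccccc2)cc(OCc2ccccc2)cc1O[C@H](c1ccc(OCc2ccccc2)c(OCc2ccccc2)c1)[C@H](O)C=O | intermediate
11 | (2R,3R)-5,7-bis(benzyloxy)-2-[3,4-bis(benzyloxy)phenyl]chromane-3,4-diol (2,3-cis; C4 epimers) | c1c(OCc5ccccc5)cc(OCc5ccccc5)c2c1O[C@H](c1ccc(OCc5ccccc5)c(OCc5ccccc5)c1)[C@H](O)C2O | intermediate (not isolated)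
12 | 5,7,3′,4′-tetra-O-benzyl-(−)-epicatechin-(4β→8)-5,7,3′,4′-tetra-O-benzyl-(+)-catechin | c1c(OCc5ccccc5)cc(OCc5ccccc5)c2c1O[C@H](c1ccc(OCc5ccccc5)c(OCc5ccccc5)c1)[C@H](O)[C@H]2c1c(OCc5ccccc5)cc(OCc5ccccc5)c2c1O[C@H](c1ccc(OCc5ccccc5)c(OCc5ccccc5)c1)[C@@H](O)C2 | intermediate
13 | (−)-epiafzelechin | Oc1ccc(cc1)[C@H]1Oc2cc(O)cc(O)c2C[C@H]1O | starting material
14 | 5,7,4′-tri-O-benzyl-(−)-epiafzelechin | C(c1ccccc1)Oc1ccc(cc1)[C@H]1Oc2cc(OCc3ccccc3)cc(OCc3ccccc3)c2C[C@H]1O | intermediate
15 | (2R,3R,4S)-5,7,4′-tri-O-benzyl-4β-(2-ethoxyethoxy)epiafzelechin | C(c1ccccc1)Oc1ccc(cc1)[C@H]1Oc2cc(OCc3ccccc3)cc(OCc3ccccc3)c2[C@H](OCCOCC)[C@H]1O | intermediate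
16 | 5,7,4′-tri-O-benzyl-epiafzelechin-(4β→8)-5,7,3′,4′-tetra-O-benzyl-epicatechin-(4β→8)-5,7,3′,4′-tetra-O-benzyl-catechin | C(c5ccccc5)Oc1ccc([C@H]2Oc3cc(OCc5ccccc5)cc(OCc5ccccc5)c3[C@H](c3c(OCc5ccccc5)cc(OCc5ccccc5)c4c3O[C@H](c3ccc(OCc5ccccc5)c(OCc5ccccc5)c3)[C@H](O)[C@H]4c3c(OCc5ccccc5)cc(OCc5ccccc5)c4c3O[C@H](c3ccc(OCc5ccccc5)c(OCc5ccccc5)c3)[C@@H](O)C4)[C@H]2O)cc1 | intermediate
17 | epiafzelechin-(4β→8)-epicatechin-(4β→8)-catechin (CNP0158921.1) | Oc1ccc([C@H]2Oc3cc(O)cc(O)c3[C@H](c3c(O)cc(O)c4c3O[C@H](c3ccc(O)c(O)c3)[C@H](O)[C@H]4c3c(O)cc(O)c4c3O[C@H](c3ccc(O)c(O)c3)[C@@H](O)C4)[C@H]2O)cc1 | target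

**Step count**

Total: 10 steps. Longest linear sequence: 7 steps (steps 2, 3, 4, 5, 6, 9, 10).

**Steps most likely to fail**

Step 6 (Proposed new method). The acyclic C2–O1 benzylic ether may ionise before ring closure, which would scramble C2 or cleave the tether. The hydroxy aldehyde may also isomerise by enolisation, and the product may attack the cation and oligomerise. The fallback uses only known chemistry and takes ring C of the middle unit from the chiral pool. It sets out from 2. Commercial (−)-epicatechin is benzylated (BnBr, K2CO3, DMF) to 5,7,3′,4′-tetra-O-benzyl-(−)-epicatechin F1. F1 is oxidised at C4 with DDQ and 2-ethoxyethanol in CH2Cl2 to 5,7,3′,4′-tetra-O-benzyl-4β-(2-ethoxyethoxy)epicatechin F2. F2 is coupled with an excess of 2 under TMSOTf in CH2Cl2 at −78 → −20 °C, and the route is rejoined at 12.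

Step 3. Ionisation at the electron-rich, hindered benzylic carbon may erode the inversion, or the hindered alcohol may fail to react. The fallback forms the ether with retention, without breaking the carbinol C–O bond. It sets out from 6, which is oxidised with Dess–Martin periodinane to [3,4-bis(benzyloxy)phenyl][(4R)-2,2-dimethyl-1,3-dioxolan-4-yl]methanone F3. Felkin–Anh reduction of F3 with LiBH(s-Bu)3 in THF at −78 °C should give the syn carbinol (R)-[3,4-bis(benzyloxy)phenyl][(4R)-2,2-dimethyl-1,3-dioxolan-4-yl]methanol F4, which is also the minor product of step 2. F4 is O-arylated with 1,3-bis(benzyloxy)-5-iodobenzene under Ullmann-type conditions (CuI, 3,4,7,8-tetramethyl-1,10-phenanthroline, Cs2CO3, toluene, 110 °C), and the route is rejoined at 8.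

Step 5. The free 2-hydroxy-3-aryloxy aldehyde may over-oxidise, lose the aryloxide by β-elimination, epimerise at C3 through its enol, or be lost as hemiacetal dimers. The fallback masks the secondary hydroxyl and makes the aldehyde by a different oxidation. It sets out from 9, which is silylated (Et3SiCl, imidazole, CH2Cl2) to the bis(triethylsilyl) ether F5. Swern oxidation of F5 ((COCl)2, DMSO, CH2Cl2, −78 → −30 °C, then Et3N), which converts primary triethylsilyl ethers directly into aldehydes while secondary ones survive, gives the 2-O-triethylsilyl aldehyde F6. F6 is treated with 2 and BF3·OEt2 as in step 6 to give the 3-O-triethylsilyl dimer F7. Desilylation with Bu4NF in THF rejoins the route at 12.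

**Further compounds**

F1 | step 6 | 5,7,3′,4′-tetra-O-benzyl-(−)-epicatechin | c1c(OCc5ccccc5)cc(OCc5ccccc5)c2c1O[C@H](c1ccc(OCc5ccccc5)c(OCc5ccccc5)c1)[C@H](O)C2
F2 | step 6 | 5,7,3′,4′-tetra-O-benzyl-4β-(2-ethoxyethoxy)-(−)-epicatechin | c1c(OCc5ccccc5)cc(OCc5ccccc5)c2c1O[C@H](c1ccc(OCc5ccccc5)c(OCc5ccccc5)c1)[C@H](O)[C@H]2OCCOCC
F3 | step 3 | [3,4-bis(benzyloxy)phenyl][(4R)-2,2-dimethyl-1,3-dioxolan-4-yl]methanone | O=C(c1ccc(OCc2ccccc2)c(OCc2ccccc2)c1)[C@H]1COC(C)(C)O1
F4 | step 3 | (R)-[3,4-bis(benzyloxy)phenyl][(4R)-2,2-dimethyl-1,3-dioxolan-4-yl]methanol | O[C@H](c1ccc(OCc2ccccc2)c(OCc2ccccc2)c1)[C@H]1COC(C)(C)O1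
F5 | step 5 | (2R,3R)-3-[3,5-bis(benzyloxy)phenoxy]-3-[3,4-bis(benzyloxy)phenyl]-1,2-bis(triethylsilyloxy)propane | c1c(OCc2ccccc2)cc(OCc2ccccc2)cc1O[C@H](c1ccc(OCc2ccccc2)c(OCc2ccccc2)c1)[C@H](O[Si](CC)(CC)CC)CO[Si](CC)(CC)CC
F6 | step 5 | (2S,3R)-3-[3,5-bis(benzyloxy)phenoxy]-3-[3,4-bis(benzyloxy)phenyl]-2-(triethylsilyloxy)propanal | c1c(OCc2ccccc2)cc(OCc2ccccc2)cc1O[C@H](c1ccc(OCc2ccccc2)c(OCc2ccccc2)c1)[C@H](O[Si](CC)(CC)CC)C=O
F7 | step 5 | 3-O-triethylsilyl-5,7,3′,4′-tetra-O-benzyl-epicatechin-(4β→8)-5,7,3′,4′-tetra-O-benzyl-catechin | c1c(OCc5ccccc5)cc(OCc5ccccc5)c2c1O[C@H](c1ccc(OCc5ccccc5)c(OCc5ccccc5)c1)[C@H](O[Si](CC)(CC)CC)[C@H]2c1c(OCc5ccccc5)cc(OCc5ccccc5)c2c1O[C@H](c1ccc(OCc5ccccc5)c(OCc5ccccc5)c1)[C@@H](O)C2
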